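Ring C is disconnected at three bonds at once: O1–C8a, C4–C4a and O1–C2. The feature exploited lies in ring A: C4a and C8a are neighbours that carry the C4 carbonyl carbon and O1, while C5, C6, C7 and C8 all bear oxygen, so ring A corresponds to a symmetrical 3,4,5,6-tetramethoxybenzyne and no regiochemical question arises. In one operation this aryne, released by fluoride from a hexasubstituted ortho-silylaryl triflate, should insert into the carboxyl C–O bond of a 3-[3,4-bis(benzyloxy)phenyl]propiolic acid, and the ortho-hydroxyaryl ynone so formed should close to the chromone. Afterwards only the chelated C5 methyl ether and two benzyl ethers need cleaving.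

Key step: step 6

Remark: compounds 1 and 9 are taken as purchasable; a sequence run in one flask without purification is counted as one step, and the species it passes through are numbered. The target has no stereocenter.

Step 1
Reactants: 1 1,2,3,4-tetramethoxybenzene
Product: 4 2,3,4,5-tetramethoxyphenol, via (2,3,4,5-tetramethoxyphenyl)lithium 2 (not isolated), via dimethyl (2,3,4,5-tetramethoxyphenyl)boronate 3 (not isolated)
Conditions: n-BuLi, TMEDA, THF, 0 °C; B(OMe)3, −78 °C → rt; AcOH, 30% aq. H2O2, 0 °C → rt
Reagents that add atoms: hydrogen peroxide, OO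
Why: Directed ortho-lithiation at the only kind of ring hydrogen (each lies ortho to a methoxy group), borylation and oxidative aryl shift from boron to oxygen (lithiation–borylation–oxidation) should give a single phenol, the acidic peroxide being chosen to spare the electron-rich product.

Step 2
Reactants: 4 2,3,4,5-tetramethoxyphenol
Product: 5 2-bromo-3,4,5,6-tetramethoxyphenol
Conditions: NBS, CH2Cl2, −78 → 0 °C, dark
Reagents that add atoms: N-bromosuccinimide, O=C1CCC(=O)N1Br
Why: Electrophilic aromatic bromination can occur only at the one remaining ring position, which is ortho to the hydroxyl group and strongly activated, and the cold anhydrous medium should disfavour oxidation to a quinone.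

Step 3
Reactants: 5 2-bromo-3,4,5,6-tetramethoxyphenol
Product: 8 3,4,5,6-tetramethoxy-2-(trimethylsilyl)phenyl trifluoromethanesulfonate, via (2-bromo-3,4,5,6-tetramethoxyphenoxy)trimethylsilane 6 (not isolated), via lithium 2,3,4,5-tetramethoxy-6-(trimethylsilyl)phenoxide 7 (not isolated)
Conditions: HMDS, THF, reflux, then volatiles removed in vacuo; n-BuLi, THF, −100 °C; Tf2O, −100 °C → rt
Reagents that add atoms: hexamethyldisilazane, C[Si](C)(C)N[Si](C)(C)C; trifluoromethanesulfonic anhydride, O=S(=O)(OS(=O)(=O)C(F)(F)F)C(F)(F)F
Why: O-silylation, bromine–lithium exchange and retro-Brook shift of silicon from oxygen to the adjacent carbanion should give a lithium phenoxide that is triflated in the same flask, the standard access to ortho-silylaryl triflates.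

Step 4
Reactants: 9 3,4-bis(benzyloxy)benzaldehyde
Product: 10 1,2-bis(benzyloxy)-4-(2,2-dibromoethenyl)benzene
Conditions: CBr4, PPh3, Zn, CH2Cl2, rt
Reagents that add atoms: carbon tetrabromide, BrC(Br)(Br)Br
Why: Corey–Fuchs dibromoolefination, a Wittig reaction of the ylide Ph3P=CBr2 with a non-enolisable aromatic aldehyde whose benzyl ethers are inert.

Step 5
Reactants: 10 1,2-bis(benzyloxy)-4-(2,2-dibromoethenyl)benzene
Product: 13 3-[3,4-bis(benzyloxy)phenyl]prop-2-ynoic acid, via lithium [3,4-bis(benzyloxy)phenyl]acetylide 11 (not isolated), via lithium 3-[3,4-bis(benzyloxy)phenyl]propiolate 12 (not isolated)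
Conditions: n-BuLi (2.2 equiv), THF, −78 °C; CO2, −78 °C → rt; cold aq. HCl
Reagents that add atoms: carbon dioxide, O=C=O
Why: Second stage of the Corey–Fuchs reaction, in which bromine–lithium exchange, Fritsch–Buttenberg–Wiechell rearrangement and deprotonation give the lithium acetylide, which is carboxylated by CO2 and protonated cold to avoid decarboxylation.

Step 6
Reactants: 8 3,4,5,6-tetramethoxy-2-(trimethylsilyl)phenyl trifluoromethanesulfonate (1.5 equiv); 13 3-[3,4-bis(benzyloxy)phenyl]prop-2-ynoic acid
Product: 16 2-[3,4-bis(benzyloxy)phenyl]-5,6,7,8-tetramethoxy-4H-chromen-4-one, via 3,4,5,6-tetramethoxybenzyne 14 (not isolated), via ortho-hydroxyaryl ynone 15 (not isolated)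
Conditions: CsF (4 equiv), THF, 125 °C, sealed tube
Reagents that add atoms: none
Why: Fluoride attacks silicon in 8 and loss of triflate gives aryne 14; the cesium carboxylate of 13 adds through oxygen, the ortho aryl anion so generated attacks its own ester carbonyl through a four-membered transition state, and collapse of that adduct moves the acyl group from oxygen to carbon, leaving the phenoxide of ynone 15. The closest known reaction type is the fluoride-mediated insertion of arynes into the C–O bond of carboxylic acids (addition followed by an anionic Fries-type acyl shift), which with 3-arylpropiolic acids is known to run on to flavones. Ring C then closes by 6-endo-dig conjugate addition of the C8a phenoxide oxygen to the ynone β-carbon (C2), and the C3 carbanion takes up the proton originally supplied by the acid, so the product is simply the sum of 13 and 14. No stereocenter is formed. Regioselectivity needs no control, because the aryne has a mirror plane through the middle of its triple bond with a methoxy group next to each terminus, so both orientations of addition give the same adduct. What must be secured is chemoselectivity: acyl transfer has to outrun protonation of the aryl anion, which the intramolecular pathway, the aprotic medium, the excess CsF that keeps the acid as its carboxylate and the high temperature favour, and 6-endo has to beat 5-exo closure, which the polarisation of the ynone (electrophilic β-carbon, conjugated 4-pyranone as product) favours under basic conditions.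

Step 7
Reactants: 16 2-[3,4-bis(benzyloxy)phenyl]-5,6,7,8-tetramethoxy-4H-chromen-4-one
Product: 18 sideritiflavone, via boron chelate 17 (not isolated)
Conditions: BCl3 (1 M in CH2Cl2, excess), C6HMe5, CH2Cl2, −78 → 0 °C; then aq. HCl, rt
Reagents that add atoms: none
Why: Lewis-acid ether cleavage, in which BCl3 bound to the C4 carbonyl forms a six-membered chelate with O5 and removes only that methyl group from ring A (the C6 to C8 methoxy groups lack this assistance), while the benzyl ethers ionise at low temperature and pentamethylbenzene captures the benzyl cations by Friedel–Crafts alkylation.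

Compound list
1 | 1,2,3,4-tetramethoxybenzene | COc1ccc(OC)c(OC)c1OC | starting material
2 | (2,3,4,5-tetramethoxyphenyl)lithium | [Li]c1cc(OC)c(OC)c(OC)c1OC | intermediate
3 | dimethyl (2,3,4,5-tetramethoxyphenyl)boronate | COB(OC)c1cc(OC)c(OC)c(OC)c1OC | intermediate
4 | 2,3,4,5-tetramethoxyphenol | Oc1cc(OC)c(OC)c(OC)c1OC | intermediate
5 | 2-bromo-3,4,5,6-tetramethoxyphenol | Oc1c(Br)c(OC)c(OC)c(OC)c1OC | intermediate
6 | (2-bromo-3,4,5,6-tetramethoxyphenoxy)trimethylsilane | C[Si](C)(C)Oc1c(Br)c(OC)c(OC)c(OC)c1OC | intermediate
7 | lithium 2,3,4,5-tetramethoxy-6-(trimethylsilyl)phenoxide | [Li+].[O-]c1c([Si](C)(C)C)c(OC)c(OC)c(OC)c1OC | intermediate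
8 | 3,4,5,6-tetramethoxy-2-(trimethylsilyl)phenyl trifluoromethanesulfonate | COc1c(OC)c(OC)c(OS(=O)(=O)C(F)(F)F)c([Si](C)(C)C)c1OC | intermediate
9 | 3,4-bis(benzyloxy)benzaldehyde | O=Cc1ccc(OCc2ccccc2)c(OCc2ccccc2)c1 | starting material
10 | 1,2-bis(benzyloxy)-4-(2,2-dibromoethenyl)benzene | BrC(Br)=Cc1ccc(OCc2ccccc2)c(OCc2ccccc2)c1 | intermediate
11 | lithium [3,4-bis(benzyloxy)phenyl]acetylide | [Li]C#Cc1ccc(OCc2ccccc2)c(OCc2ccccc2)c1 | intermediate
12 | lithium 3-[3,4-bis(benzyloxy)phenyl]propiolate | [Li+].[O-]C(=O)C#Cc1ccc(OCc2ccccc2)c(OCc2ccccc2)c1 | intermediate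
13 | 3-[3,4-bis(benzyloxy)phenyl]prop-2-ynoic acid | OC(=O)C#Cc1ccc(OCc2ccccc2)c(OCc2ccccc2)c1 | intermediate
14 | 3,4,5,6-tetramethoxybenzyne | COC1=C(OC)C(OC)=C(OC)C#C1 | intermediate
15 | 3-[3,4-bis(benzyloxy)phenyl]-1-(2-hydroxy-3,4,5,6-tetramethoxyphenyl)prop-2-yn-1-one (present as its cesium phenoxide) | COc1c(OC)c(OC)c(C(=O)C#Cc2ccc(OCc3ccccc3)c(OCc3ccccc3)c2)c(O)c1OC | intermediate
16 | 2-[3,4-bis(benzyloxy)phenyl]-5,6,7,8-tetramethoxy-4H-chromen-4-one | COc1c(OC)c(OC)c2c(=O)cc(-c3ccc(OCc4ccccc4)c(OCc4ccccc4)c3)oc2c1OC | intermediate
17 | 2-(2-chloro-1,3,2-benzodioxaborol-5-yl)-5-[(dichloroboranyl)oxy]-6,7,8-trimethoxy-4H-chromen-4-one (boron held by O5 and the C4 carbonyl) | COc1c(OC)c(OB(Cl)Cl)c2c(=O)cc(-c3ccc4OB(Cl)Oc4c3)oc2c1OC | intermediate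
18 | sideritiflavone, 2-(3,4-dihydroxyphenyl)-5-hydroxy-6,7,8-trimethoxy-4H-chromen-4-one | COc1c(OC)c(O)c2c(=O)cc(-c3ccc(O)c(O)c3)oc2c1OC | target

Total step count: 7 (steps 1 to 3 make the aryne precursor, steps 4 and 5 the acid, steps 6 and 7 join and finish).
Longest linear sequence: 5 steps (1, 2, 3, 6, 7).

Steps most likely to fail

Step 6. The aryl anion may be protonated before the acyl group has migrated, so that the sequence stops at the aryl ester. The propiolate may also lose CO2 at 125 °C, or the phenoxide may close onto the α-carbon. The fallback builds ring C by the classical chalcone route; it sets out from 4 and 9 and comes back at 16. Phenol 4 should be C-acetylated at its only free position, ortho to the hydroxyl group, with Ac2O and BF3·OEt2 at 80 °C (Fries-type acylation) to give 1-(2-hydroxy-3,4,5,6-tetramethoxyphenyl)ethan-1-one F1. Claisen–Schmidt condensation of this ketone with aldehyde 9 (KOH, EtOH, rt) should give (E)-3-[3,4-bis(benzyloxy)phenyl]-1-(2-hydroxy-3,4,5,6-tetramethoxyphenyl)prop-2-en-1-one F2. Oxidative cyclisation with catalytic I2 in DMSO at 130 °C should then give 16.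

Step 2. The very electron-rich phenol may be oxidised (oxidative demethylation towards a methoxybenzoquinone) faster than its ring is brominated. The fallback halogenates the masked phenol; it sets out from 4 and comes back at 5. Acetylation (Ac2O, pyridine, catalytic DMAP) should give 2,3,4,5-tetramethoxyphenyl acetate F3, whose ring is far less oxidisable but still activated at the one free position by ortho and para methoxy groups. Bromination (NBS, MeCN, rt) should give 2-bromo-3,4,5,6-tetramethoxyphenyl acetate F4, and methanolysis (K2CO3, MeOH, 0 °C) should return 5.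

Step 7. A second methyl group may be lost (at C6, once O5 is bound to boron), the chelated ether may be cleaved incompletely at the temperature used, or benzyl cations that escape the scavenger may C-benzylate ring A or ring B. The fallback separates the two deprotections; it sets out from 16 and comes back at 18. Hydrogenolysis (H2, Pd/C, EtOAc–THF, rt) should remove both benzyl groups to give 2-(3,4-dihydroxyphenyl)-5,6,7,8-tetramethoxy-4H-chromen-4-one F5. AlCl3 in MeCN at rt, followed by aq. HCl, should then cleave only the C5 ether, which is activated by chelation to the C4 carbonyl.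

Further compounds
F1 | step 6 | 1-(2-hydroxy-3,4,5,6-tetramethoxyphenyl)ethan-1-one | CC(=O)c1c(O)c(OC)c(OC)c(OC)c1OC
F2 | step 6 | (E)-3-[3,4-bis(benzyloxy)phenyl]-1-(2-hydroxy-3,4,5,6-tetramethoxyphenyl)prop-2-en-1-one | COc1c(OC)c(OC)c(C(=O)/C=C/c2ccc(OCc3ccccc3)c(OCc3ccccc3)c2)c(O)c1OC
F3 | step 2 | 2,3,4,5-tetramethoxyphenyl acetate | CC(=O)Oc1cc(OC)c(OC)c(OC)c1OC
F4 | step 2 | 2-bromo-3,4,5,6-tetramethoxyphenyl acetate | CC(=O)Oc1c(Br)c(OC)c(OC)c(OC)c1OC
F5 | step 7 | 2-(3,4-dihydroxyphenyl)-5,6,7,8-tetramethoxy-4H-chromen-4-one | COc1c(OC)c(OC)c2c(=O)cc(-c3ccc(O)c(O)c3)oc2c1OC
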